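## Structural features

The target is a flavone with no stereocentre: benzene ring A is fused through C4a–C8a to the 4-pyranone ring C, and ring B is attached to C2 by a single aryl–aryl-type bond. Ring A is fully substituted (free hydroxyl at C5, methoxyls at C6, C7 and C8), ring C carries a methoxyl at C3, and ring B is the symmetric 3',5'-dihydroxy-4'-methoxyphenyl group. Because the target is achiral, no stereocentres stand next to each other; the one centre made on the way (C2) is temporary and is carried as a racemate. The real difficulty is telling eight oxygens apart: three must end as free phenols and five as methyl ethers, and O5 and O3 both sit next to the C4 carbonyl. Fragile points are the electron-rich phenols (oxidation), the C2=C3 bond of the pyranone (over-reduction, ring opening by strong alkali), and, among the intermediates, a C–O bond that is benzylic and propargylic at once. The key step uses three facts: C3 bears oxygen, C4 is bonded to C4a, and the ring A building block has exactly one unsubstituted carbon, flanked by two oxygens. An aryl ether of a 1-arylprop-2-yn-1-ol therefore already holds O1–C2; its internal alkyne carbon becomes the C3 carbonyl and its terminal carbon becomes C4, bonded to C4a. Ring B also has two aryl C–H positions (C2', C6') that the same carbene could reach through a five-membered closure, and with benzyl ethers on O3' and O5' they would be about as nucleophilic as the ring A carbon. In this plan O3' and O5' are therefore carried as bulky, electron-poor pivalate esters, and only O5 as a benzyl ether.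

## Logic of the disconnections

23 is traced to 22 and then to 21 by cutting the O5–benzyl bond and the two ring B O–acyl bonds. These protecting groups keep O5 distinct from the methoxyls and keep ring B electron-poor until the end. The forward steps must spare C2=C3 (hydrogenolysis) and the pyranone (methanolysis).

21 is traced to 20 by cutting the O3–CH3 bond, because the C3 oxygen arrives as a hydroxyl. The forward methylation needs the 3-hydroxyl to be the only free hydroxyl, which the benzyl ether and the pivalates ensure.

20 is traced to 18 (through 19) by removing the C4 carbonyl oxygen. This leaves a C3 ketone with a C4 methylene and a C2–H, the oxidation pattern that the key step delivers. The forward oxidation must choose C4 over C2.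

18 is traced to 17 by cutting the C4–C4a bond and removing the C3 carbonyl oxygen. Ring C opens to an ether that links two separate arenes and carries a terminal alkyne, so all three rings are reduced to one ether linkage. The forward step needs oxygen transfer to the alkyne to be faster than any other gold-triggered event, and needs ring A to be far more nucleophilic than ring B.

17 is traced to 16 and 9 by cutting the O1–C2 ether bond, which gives two halves of similar size. The forward step needs an SN2 etherification at a secondary benzylic propargylic carbon without ionisation, and 9 must have a single free hydroxyl.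

16 is traced to 14 and 15 by cutting the C2–C3 bond. The forward addition must be faster at the aldehyde than at the hindered aryl esters.

14 is traced through 13 and 12 to 10 by two redox adjustments and by cutting the two O–pivaloyl bonds. The forward reduction must touch only the carboxylic acid.

9 is traced through 6 and 5 to 2, and then to 1, by cutting the O–benzyl bond and converting two C–O bonds into C–Br bonds. The symmetry of 2 and one-at-a-time bromine–lithium exchange differentiate the two oxygens without a statistical step. The forward bromination must place both bromines next to the outer methoxyls.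

## Other disconnections considered

Alternative 1: The cut is the O1–C2 bond of ring C. 3-Hydroxy-5,6,7,8,4'-pentamethoxy-3',5'-bis(methanesulfonyloxy)flavone A1 is traced to the aurone dibromide A2, a benzofuran-3-one whose C2 carries bromine and a bromobenzylic carbon. In the forward step hot ethanolic KOH would open the five-membered ring at O–C2, and the phenoxide would reclose on the benzylic carbon to give ring C with the 3-hydroxyl in place.
- In its favour: it needs no noble metal, ring A is fully substituted so bromine can only add to the exocyclic alkene, and the C3 oxygen appears at the right oxidation level without a separate C4 oxidation. On that last point it is better than the chosen plan.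
- Against it here: A1 carries a methoxyl at C5, so after 3-O-methylation the end game needs a selective Lewis-acid demethylation at O5 next to a second carbonyl-flanking methoxyl at C3. The mesylates need fairly strong base for removal. The rearrangement competes with simple dehydrobromination back to an aurone, and that balance depends on the substituent peri to the carbonyl.
- Comparison: structurally, the chosen plan fixes the O5/O3 distinction from the first ring A step, whereas this one has to recover it at the end. Mechanistically it is classical ionic chemistry against a gold carbene. In step count the two are about equal.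

Alternative 2: The cut is the C5–C4a bond, so that ring A is built onto a finished pyranone. 3',5'-Bis(benzyloxy)-5-hydroxy-3,6,7,8,4'-pentamethoxyflavone A3 is traced to the cyclobutenone A4. In the forward step heating would open the four-membered ring (4π) to a dienylketene, which closes (6π) onto the free pyranone carbon next to the carbonyl and tautomerises to the 5-hydroxyl.
- In its favour: the three methoxyls and the free 5-hydroxyl of ring A come out already differentiated, the 3-methoxyl is present beforehand, and A3 is one hydrogenolysis from the target. In end-game economy and in avoiding any C4 oxidation it is better than the chosen plan, and it equals it in regiochemical certainty on ring A.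
- Against it here: A4 requires a pyranone metalated next to the ring oxygen to add to a squaric diester, in the presence of the pyranone's own carbonyl. The 6π closure must also engage an electron-poor pyranone double bond, for which there is less precedent than for arenes or simple alkenes.
- Comparison: the structure is reached more directly and the mechanism is a neutral, reagent-free pericyclic cascade. The step count could be lower, but the risk is concentrated in making A4, whereas the chosen plan spreads smaller risks over standard steps.

Alternative 3: The cuts are C4a–C4, C4–C3 and O1–C2. 3',5'-Bis(benzyloxy)-5,6,7,8,4'-pentamethoxyflavone A5 is traced to 2-iodo-3,4,5,6-tetramethoxyphenol A6, 1,3-bis(benzyloxy)-5-ethynyl-2-methoxybenzene A7 and carbon monoxide A8. In the forward step PdCl2(PPh3)2 in Et2NH would give an aroylpalladium species, couple it with the alkyne to an ynone and let the phenol close ring C.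
- In its favour: three bonds and a ring form in one operation from two fragments of equal size, on well-established palladium chemistry. In convergence and in the step count up to the flavone it is better than the chosen plan.
- Against it here: A5 has no oxygen at C3 and a methoxyl in place of the 5-hydroxyl. The end game would need C3 hydroxylation of the enone, methylation and then selective O5 demethylation beside the new 3-methoxyl. Five-membered closure to an aurone competes with the six-membered closure, oxidative addition into an iodide flanked by hydroxyl and methoxyl on a very electron-rich ring is slow, and CO must be handled.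
- Comparison: the chosen plan builds the C3 oxygen and the O5 distinction into the skeleton-forming step, whereas this one adds them afterwards. The early advantage in step count is therefore largely used up at the end.

Key step: step 10

Remark on the chemistry: the C2 centre of 16–19 is carried as the racemate because it becomes sp2 in 20; 1, 10 and 15 (as a THF solution) are taken as purchasable. Me4tBuXPhos is 2-(di-tert-butylphosphino)-3,4,5,6-tetramethyl-2',4',6'-triisopropylbiphenyl.

## Steps

Step 1
Reactants: 1 1,2,3-trimethoxybenzene
Product: 2 1,5-dibromo-2,3,4-trimethoxybenzene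
Conditions: NBS (2.1 equiv), MeCN, 0 °C → rt
Reagents that add atoms: N-bromosuccinimide, O=C1CCC(=O)N1Br
Why: Electrophilic aromatic bromination; the two outer methoxyls direct ortho/para to C4 and C6, while the twisted central methoxyl hardly activates C5, so after the first bromine the second should enter the other flank and give the symmetric dibromide.

Step 2
Reactants: 2 1,5-dibromo-2,3,4-trimethoxybenzene
Product: 5 5-bromo-2,3,4-trimethoxyphenol, via aryllithium 3 (not isolated), via lithium aryltrimethoxyborate 4 (not isolated)
Conditions: n-BuLi (1.0 equiv), THF, −78 °C; B(OMe)3, −78 → 0 °C; AcOH, 30% H2O2, 0 °C → rt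
Reagents that add atoms: n-butyllithium, [Li]CCCC (lithium of 3); trimethyl borate, COB(OC)OC (borate of 4); hydrogen peroxide, OO (phenol oxygen of 5)
Why: Bromine–lithium exchange with one equivalent should stop after one bromine because the two are equivalent and the aryllithium resists a second exchange; borate formation and peroxide-induced 1,2-aryl shift (boronate oxidation) then give the phenol.

Step 3
Reactants: 5 5-bromo-2,3,4-trimethoxyphenol
Product: 6 1-(benzyloxy)-5-bromo-2,3,4-trimethoxybenzene
Conditions: BnBr, K2CO3, DMF, rt
Reagents that add atoms: benzyl bromide, BrCc1ccccc1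
Why: Williamson etherification of the only phenol; the benzyl ether keeps this oxygen a donor for the later ring closure and comes off by hydrogenolysis at the end.

Step 4
Reactants: 6 1-(benzyloxy)-5-bromo-2,3,4-trimethoxybenzene
Product: 9 5-(benzyloxy)-2,3,4-trimethoxyphenol, via aryllithium 7 (not isolated), via lithium aryltrimethoxyborate 8 (not isolated)
Conditions: n-BuLi (1.05 equiv), THF, −78 °C; B(OMe)3, −78 → 0 °C; AcOH, 30% H2O2, 0 °C → rt
Reagents that add atoms: n-butyllithium, [Li]CCCC (lithium of 7); trimethyl borate, COB(OC)OC (borate of 8); hydrogen peroxide, OO (phenol oxygen of 9)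
Why: The same exchange–borylation–oxidation sequence; at −78 °C the exchange is much faster than deprotonation of the benzyl ether, and the acidic peroxide medium limits oxidation of the electron-rich phenol.

Step 5
Reactants: 10 3,5-dihydroxy-4-methoxybenzoic acid
Product: 12 3,5-bis[(2,2-dimethylpropanoyl)oxy]-4-methoxybenzoic acid, via mixed pivalic anhydride 11 (not isolated)
Conditions: PivCl (3.3 equiv), pyridine, DMAP (cat.), CH2Cl2, 0 °C → rt; then H2O, rt; aq. HCl work-up
Reagents that add atoms: pivaloyl chloride, CC(C)(C)C(Cl)=O; water, O (hydrolysis of 11, may supply one carboxyl oxygen)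
Why: O-acylation of both phenols; the carboxyl group is acylated too, but the mixed anhydride is hydrolysed by water and pyridine while the hindered aryl pivalates persist.

Step 6
Reactants: 12 3,5-bis[(2,2-dimethylpropanoyl)oxy]-4-methoxybenzoic acid
Product: 13 5-(hydroxymethyl)-2-methoxy-1,3-phenylene bis(2,2-dimethylpropanoate)
Conditions: BH3·SMe2 (1.5 equiv), THF, 0 °C → rt; MeOH
Reagents that add atoms: none
Why: Chemoselective borane reduction of a carboxylic acid through its acyloxyborane; hindered aryl esters are reduced far more slowly.

Step 7
Reactants: 13 5-(hydroxymethyl)-2-methoxy-1,3-phenylene bis(2,2-dimethylpropanoate)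
Product: 14 5-formyl-2-methoxy-1,3-phenylene bis(2,2-dimethylpropanoate)
Conditions: Dess–Martin periodinane (1.2 equiv), CH2Cl2, rt
Reagents that add atoms: none
Why: Dess–Martin oxidation of a primary benzylic alcohol stops at the aldehyde and leaves the esters alone.

Step 8
Reactants: 14 5-formyl-2-methoxy-1,3-phenylene bis(2,2-dimethylpropanoate); 15 ethynylmagnesium bromide
Product: 16 racemic 5-(1-hydroxyprop-2-yn-1-yl)-2-methoxy-1,3-phenylene bis(2,2-dimethylpropanoate)
Conditions: 15 (1.3 equiv, 0.5 M in THF), THF, −78 → −20 °C; aq. NH4Cl
Reagents that add atoms: none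
Why: Grignard 1,2-addition; the aldehyde, activated by two meta acyloxy groups, should react far faster than the hindered pivalates at low temperature, and the new carbinol centre (later C2) is formed without control because it is destroyed in step 11.

Step 9
Reactants: 16 racemic 5-(1-hydroxyprop-2-yn-1-yl)-2-methoxy-1,3-phenylene bis(2,2-dimethylpropanoate); 9 5-(benzyloxy)-2,3,4-trimethoxyphenol
Product: 17 racemic 5-{1-[5-(benzyloxy)-2,3,4-trimethoxyphenoxy]prop-2-yn-1-yl}-2-methoxy-1,3-phenylene bis(2,2-dimethylpropanoate)
Conditions: PPh3, DIAD, THF, 0 °C → rt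
Reagents that add atoms: none
Why: Mitsunobu etherification; the phenoxide displaces the alkoxyphosphonium at the propargylic carbon by SN2 (inversion, immaterial for a racemate), and the electron-poor ring B disfavours ionisation and hence SN1 or SN2' leakage.

Step 10
Reactants: 17 racemic 5-{1-[5-(benzyloxy)-2,3,4-trimethoxyphenoxy]prop-2-yn-1-yl}-2-methoxy-1,3-phenylene bis(2,2-dimethylpropanoate)
Product: 18 racemic 5-[5-(benzyloxy)-6,7,8-trimethoxy-3-oxo-3,4-dihydro-2H-chromen-2-yl]-2-methoxy-1,3-phenylene bis(2,2-dimethylpropanoate)
Conditions: (Me4tBuXPhos)AuNTf2 (5 mol%), 3,5-dichloropyridine N-oxide (1.5 equiv), ClCH2CH2Cl, rt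
Reagents that add atoms: 3,5-dichloropyridine N-oxide, [O-][n+]1cc(Cl)cc(Cl)c1
Why: Cationic monovalent gold activates the terminal alkyne, the N-oxide oxygen adds to the internal carbon, and N–O cleavage of the vinylgold releases 3,5-dichloropyridine and leaves an α-oxo gold carbene on the former terminal carbon. The single unsubstituted ring A carbon, ortho to the ether oxygen, attacks this carbene, and rearomatisation with protodeauration gives the C3 ketone and the C4–C4a bond, a formal aryl C–H insertion that is in fact an intramolecular Friedel–Crafts alkylation. The closest known reaction type is the gold-catalysed N-oxide oxidation of aryl propargyl ethers to chroman-3-ones, with rhodium carbenoid cyclisation of aryloxy diazoketones as an older relative. Ring C closes in a six-membered mode in which the arene carbon attacks a carbene carbon tethered through C3, C2 and O1. No stereocentre is made; the racemic C2 centre from step 8 is carried through unchanged. The first selectivity needed is oxygen transfer ahead of gold-induced ionisation of the benzylic propargylic C–O bond, propargyl rearrangement or 6-endo hydroarylation, which the bulky biarylphosphine, the electron-poor N-oxide in excess and the cation-destabilising meta-pivaloyloxy groups should secure. The second is ring A against ring B: the ring A carbon has two ortho alkoxy donors and a para methoxyl and closes a six-membered ring, whereas each ring B ortho carbon is flanked by a bulky, electron-poor pivaloyloxy group and would have to close a five-membered ring. Fast intramolecular trapping should also limit a second oxidation of the carbene by the N-oxide.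

Step 11
Reactants: 18 racemic 5-[5-(benzyloxy)-6,7,8-trimethoxy-3-oxo-3,4-dihydro-2H-chromen-2-yl]-2-methoxy-1,3-phenylene bis(2,2-dimethylpropanoate)
Product: 20 5-[5-(benzyloxy)-3-hydroxy-6,7,8-trimethoxy-4-oxo-4H-chromen-2-yl]-2-methoxy-1,3-phenylene bis(2,2-dimethylpropanoate), via chroman-3,4-dione 19 (not isolated)
Conditions: SeO2 (1.2 equiv), 1,4-dioxane/H2O (30:1), 90 °C
Reagents that add atoms: selenium dioxide, O=[Se]=O
Why: Riley oxidation through the enol; only the C4 methylene has the two hydrogens needed to reach a carbonyl and its enol is conjugated with ring A, and the 3,4-dione should enolise at once through C2–H to the aromatic 3-hydroxy-4-pyranone, which removes the C2 stereocentre.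

Step 12
Reactants: 20 5-[5-(benzyloxy)-3-hydroxy-6,7,8-trimethoxy-4-oxo-4H-chromen-2-yl]-2-methoxy-1,3-phenylene bis(2,2-dimethylpropanoate)
Product: 21 5-[5-(benzyloxy)-3,6,7,8-tetramethoxy-4-oxo-4H-chromen-2-yl]-2-methoxy-1,3-phenylene bis(2,2-dimethylpropanoate)
Conditions: MeI (2 equiv), K2CO3, acetone, 50 °C
Reagents that add atoms: iodomethane, CI
Why: Williamson O-methylation of the acidic enolic 3-hydroxyl, the only free hydroxyl in the molecule; anhydrous carbonate in acetone should leave the pivalates intact.

Step 13
Reactants: 21 5-[5-(benzyloxy)-3,6,7,8-tetramethoxy-4-oxo-4H-chromen-2-yl]-2-methoxy-1,3-phenylene bis(2,2-dimethylpropanoate)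
Product: 22 5-(benzyloxy)-2-(3,5-dihydroxy-4-methoxyphenyl)-3,6,7,8-tetramethoxy-4H-chromen-4-one
Conditions: K2CO3, MeOH/THF, 40 °C; aq. NH4Cl
Reagents that add atoms: none
Why: Base-catalysed transesterification of the aryl esters with methanol; the conditions are mild enough for the 3-methoxypyranone.

Step 14
Reactants: 22 5-(benzyloxy)-2-(3,5-dihydroxy-4-methoxyphenyl)-3,6,7,8-tetramethoxy-4H-chromen-4-one
Product: 23 5-hydroxy-2-(3,5-dihydroxy-4-methoxyphenyl)-3,6,7,8-tetramethoxy-4H-chromen-4-one (5,3',5'-trihydroxy-3,6,7,8,4'-pentamethoxyflavone)
Conditions: H2 (1 atm), Pd/C (10 wt%), EtOAc/MeOH, rt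
Reagents that add atoms: none
Why: Hydrogenolysis of the aryl benzyl ether, which is eased at the position peri to the carbonyl; stopping at full conversion should spare the tetrasubstituted C2=C3 bond.

## Compound list

1 | 1,2,3-trimethoxybenzene | COc1cccc(OC)c1OC | starting material
2 | 1,5-dibromo-2,3,4-trimethoxybenzene | COc1c(Br)cc(Br)c(OC)c1OC | intermediate
3 | (5-bromo-2,3,4-trimethoxyphenyl)lithium | [Li]c1cc(Br)c(OC)c(OC)c1OC | intermediate
4 | lithium (5-bromo-2,3,4-trimethoxyphenyl)trimethoxyborate | [Li+].CO[B-](OC)(OC)c1cc(Br)c(OC)c(OC)c1OC | intermediate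
5 | 5-bromo-2,3,4-trimethoxyphenol | COc1c(O)cc(Br)c(OC)c1OC | intermediate
6 | 1-(benzyloxy)-5-bromo-2,3,4-trimethoxybenzene | COc1c(OCc2ccccc2)cc(Br)c(OC)c1OC | intermediate
7 | [5-(benzyloxy)-2,3,4-trimethoxyphenyl]lithium | [Li]c1cc(OCc2ccccc2)c(OC)c(OC)c1OC | intermediate
8 | lithium [5-(benzyloxy)-2,3,4-trimethoxyphenyl]trimethoxyborate | [Li+].CO[B-](OC)(OC)c1cc(OCc2ccccc2)c(OC)c(OC)c1OC | intermediate
9 | 5-(benzyloxy)-2,3,4-trimethoxyphenol | Oc1cc(OCc2ccccc2)c(OC)c(OC)c1OC | intermediate
10 | 3,5-dihydroxy-4-methoxybenzoic acid | COc1c(O)cc(C(=O)O)cc1O | starting material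
11 | 3,5-bis[(2,2-dimethylpropanoyl)oxy]-4-methoxybenzoic 2,2-dimethylpropanoic anhydride | COc1c(OC(=O)C(C)(C)C)cc(C(=O)OC(=O)C(C)(C)C)cc1OC(=O)C(C)(C)C | intermediate
12 | 3,5-bis[(2,2-dimethylpropanoyl)oxy]-4-methoxybenzoic acid | COc1c(OC(=O)C(C)(C)C)cc(C(=O)O)cc1OC(=O)C(C)(C)C | intermediate
13 | 5-(hydroxymethyl)-2-methoxy-1,3-phenylene bis(2,2-dimethylpropanoate) | COc1c(OC(=O)C(C)(C)C)cc(CO)cc1OC(=O)C(C)(C)C | intermediate
14 | 5-formyl-2-methoxy-1,3-phenylene bis(2,2-dimethylpropanoate) | COc1c(OC(=O)C(C)(C)C)cc(C=O)cc1OC(=O)C(C)(C)C | intermediate
15 | ethynylmagnesium bromide | C#C[Mg]Br | starting material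
16 | racemic 5-(1-hydroxyprop-2-yn-1-yl)-2-methoxy-1,3-phenylene bis(2,2-dimethylpropanoate) | C#CC(O)c1cc(OC(=O)C(C)(C)C)c(OC)c(OC(=O)C(C)(C)C)c1 | intermediate
17 | racemic 5-{1-[5-(benzyloxy)-2,3,4-trimethoxyphenoxy]prop-2-yn-1-yl}-2-methoxy-1,3-phenylene bis(2,2-dimethylpropanoate) | C#CC(Oc1cc(OCc2ccccc2)c(OC)c(OC)c1OC)c1cc(OC(=O)C(C)(C)C)c(OC)c(OC(=O)C(C)(C)C)c1 | intermediate
18 | racemic 5-[5-(benzyloxy)-6,7,8-trimethoxy-3-oxo-3,4-dihydro-2H-chromen-2-yl]-2-methoxy-1,3-phenylene bis(2,2-dimethylpropanoate) | O=C1Cc2c(OCc3ccccc3)c(OC)c(OC)c(OC)c2OC1c1cc(OC(=O)C(C)(C)C)c(OC)c(OC(=O)C(C)(C)C)c1 | intermediate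
19 | racemic 5-[5-(benzyloxy)-6,7,8-trimethoxy-3,4-dioxo-3,4-dihydro-2H-chromen-2-yl]-2-methoxy-1,3-phenylene bis(2,2-dimethylpropanoate) | O=C1C(=O)c2c(OCc3ccccc3)c(OC)c(OC)c(OC)c2OC1c1cc(OC(=O)C(C)(C)C)c(OC)c(OC(=O)C(C)(C)C)c1 | intermediate
20 | 5-[5-(benzyloxy)-3-hydroxy-6,7,8-trimethoxy-4-oxo-4H-chromen-2-yl]-2-methoxy-1,3-phenylene bis(2,2-dimethylpropanoate) | O=c1c(O)c(-c2cc(OC(=O)C(C)(C)C)c(OC)c(OC(=O)C(C)(C)C)c2)oc2c(OC)c(OC)c(OC)c(OCc3ccccc3)c12 | intermediate
21 | 5-[5-(benzyloxy)-3,6,7,8-tetramethoxy-4-oxo-4H-chromen-2-yl]-2-methoxy-1,3-phenylene bis(2,2-dimethylpropanoate) | O=c1c(OC)c(-c2cc(OC(=O)C(C)(C)C)c(OC)c(OC(=O)C(C)(C)C)c2)oc2c(OC)c(OC)c(OC)c(OCc3ccccc3)c12 | intermediate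
22 | 5-(benzyloxy)-2-(3,5-dihydroxy-4-methoxyphenyl)-3,6,7,8-tetramethoxy-4H-chromen-4-one | O=c1c(OC)c(-c2cc(O)c(OC)c(O)c2)oc2c(OC)c(OC)c(OC)c(OCc3ccccc3)c12 | intermediate
23 | 5-hydroxy-2-(3,5-dihydroxy-4-methoxyphenyl)-3,6,7,8-tetramethoxy-4H-chromen-4-one | COc1c(O)cc(-c2oc3c(OC)c(OC)c(OC)c(O)c3c(=O)c2OC)cc1O | target

## Step count and least certain steps

Total step count: 14. Longest linear sequence: 10 (steps 1–4 and then 9–14, or equally steps 5–8 and then 9–14).

Step 10 (key step). The most likely failure is that gold acts on the substrate before oxygen transfer: heterolysis of the benzylic propargylic C–O bond, or 6-endo hydroarylation of the alkyne by ring A. A second risk is further oxidation of the carbene by excess N-oxide. The fallback sets out from 17 and rejoins the route at 20, so it also bypasses step 11. It makes deliberate use of the competing hydroarylation: Ph3PAuNTf2 (or PtCl4) without oxidant should give racemic 5-[5-(benzyloxy)-6,7,8-trimethoxy-2H-chromen-2-yl]-2-methoxy-1,3-phenylene bis(2,2-dimethylpropanoate) F1. Catalytic OsO4 with N-methylmorpholine N-oxide should then add to the C3=C4 bond from the face opposite the C2 aryl group to give racemic 5-[(2,3-trans-3,4-cis)-5-(benzyloxy)-3,4-dihydroxy-6,7,8-trimethoxy-3,4-dihydro-2H-chromen-2-yl]-2-methoxy-1,3-phenylene bis(2,2-dimethylpropanoate) F2. Swern oxidation of both carbinols gives 19, which tautomerises to 20.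

Step 11. The most likely failure is attack of the oxidant at C2 instead of C4, since C2–H is also benzylic and next to the ketone; this would lead to hydroxylation at C2 and ring cleavage instead of the dione. The fallback sets out from 18 and rejoins at 20. Diazo transfer (4-acetamidobenzenesulfonyl azide, DBU, MeCN) can only be completed at the C4 methylene, which alone has two hydrogens, and should give racemic 5-[5-(benzyloxy)-4-diazo-6,7,8-trimethoxy-3-oxo-3,4-dihydro-2H-chromen-2-yl]-2-methoxy-1,3-phenylene bis(2,2-dimethylpropanoate) F3. Dimethyldioxirane in acetone then converts the diazo carbon into a carbonyl, giving 19 and hence 20.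

Step 9. The most likely failure is slow substitution by the hindered, ortho-substituted phenoxide, so that ionisation of the activated alcohol takes over and leads to C-alkylation of the electron-rich phenol or to an allenyl ether. The fallback sets out from 16 and rejoins at 17. Acetylation (Ac2O, pyridine) gives racemic 5-[1-(acetyloxy)prop-2-yn-1-yl]-2-methoxy-1,3-phenylene bis(2,2-dimethylpropanoate) F4. Copper-catalysed propargylic etherification with 9 (Cu(MeCN)4BF4, a 2,6-bis(oxazolinyl)pyridine ligand, iPr2NEt, trifluorotoluene, 0 °C) then proceeds through a copper allenylidene, which the terminal alkyne makes possible, and delivers the oxygen nucleophile to the propargylic carbon.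

Step 2. The most likely failure is loss of control over the exchange (double exchange, or protonation of the aryllithium to debrominated material), followed by over-oxidation of the electron-rich phenol by peroxide. The fallback sets out from 1 and rejoins at 5, so it bypasses 2. Vilsmeier formylation (POCl3, DMF) gives 2,3,4-trimethoxybenzaldehyde F5. Bromination (NBS, MeCN) goes ortho to the 4-methoxyl and meta to the formyl group to give 5-bromo-2,3,4-trimethoxybenzaldehyde F6. Baeyer–Villiger oxidation (mCPBA, CH2Cl2) with migration of the electron-rich aryl group gives 5-bromo-2,3,4-trimethoxyphenyl formate F7, and methanolysis (K2CO3, MeOH) gives 5.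

## Further compounds

F1 | step 10 | racemic 5-[5-(benzyloxy)-6,7,8-trimethoxy-2H-chromen-2-yl]-2-methoxy-1,3-phenylene bis(2,2-dimethylpropanoate) | COc1c(OC(=O)C(C)(C)C)cc(C2C=Cc3c(OCc4ccccc4)c(OC)c(OC)c(OC)c3O2)cc1OC(=O)C(C)(C)C
F2 | step 10 | racemic 5-[(2,3-trans-3,4-cis)-5-(benzyloxy)-3,4-dihydroxy-6,7,8-trimethoxy-3,4-dihydro-2H-chromen-2-yl]-2-methoxy-1,3-phenylene bis(2,2-dimethylpropanoate), one enantiomer drawn | O[C@H]1[C@@H](O)c2c(OCc3ccccc3)c(OC)c(OC)c(OC)c2O[C@@H]1c1cc(OC(=O)C(C)(C)C)c(OC)c(OC(=O)C(C)(C)C)c1
F3 | step 11 | racemic 5-[5-(benzyloxy)-4-diazo-6,7,8-trimethoxy-3-oxo-3,4-dihydro-2H-chromen-2-yl]-2-methoxy-1,3-phenylene bis(2,2-dimethylpropanoate) | [N-]=[N+]=C1C(=O)C(c2cc(OC(=O)C(C)(C)C)c(OC)c(OC(=O)C(C)(C)C)c2)Oc2c(OC)c(OC)c(OC)c(OCc3ccccc3)c21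
F4 | step 9 | racemic 5-[1-(acetyloxy)prop-2-yn-1-yl]-2-methoxy-1,3-phenylene bis(2,2-dimethylpropanoate) | C#CC(OC(C)=O)c1cc(OC(=O)C(C)(C)C)c(OC)c(OC(=O)C(C)(C)C)c1
F5 | step 2 | 2,3,4-trimethoxybenzaldehyde | COc1ccc(C=O)c(OC)c1OC
F6 | step 2 | 5-bromo-2,3,4-trimethoxybenzaldehyde | COc1c(Br)cc(C=O)c(OC)c1OC
F7 | step 2 | 5-bromo-2,3,4-trimethoxyphenyl formate | COc1c(Br)cc(OC=O)c(OC)c1OC
A1 | alternative 1 | 3-hydroxy-5,6,7,8,4'-pentamethoxy-3',5'-bis(methanesulfonyloxy)flavone | O=c1c(O)c(-c2cc(OS(C)(=O)=O)c(OC)c(OS(C)(=O)=O)c2)oc2c(OC)c(OC)c(OC)c(OC)c12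
A2 | alternative 1 | 2-bromo-2-{bromo[4-methoxy-3,5-bis(methanesulfonyloxy)phenyl]methyl}-4,5,6,7-tetramethoxy-1-benzofuran-3(2H)-one (racemic, relative configuration left open) | O=C1c2c(OC)c(OC)c(OC)c(OC)c2OC1(Br)C(Br)c1cc(OS(C)(=O)=O)c(OC)c(OS(C)(=O)=O)c1
A3 | alternative 2 | 3',5'-bis(benzyloxy)-5-hydroxy-3,6,7,8,4'-pentamethoxyflavone | O=c1c(OC)c(-c2cc(OCc3ccccc3)c(OC)c(OCc3ccccc3)c2)oc2c(OC)c(OC)c(OC)c(O)c12
A4 | alternative 2 | racemic 4-{6-[3,5-bis(benzyloxy)-4-methoxyphenyl]-5-methoxy-4-oxo-4H-pyran-2-yl}-2,3,4-trimethoxycyclobut-2-en-1-one | COC1=C(OC)C(OC)(c2cc(=O)c(OC)c(-c3cc(OCc4ccccc4)c(OC)c(OCc4ccccc4)c3)o2)C1=O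
A5 | alternative 3 | 3',5'-bis(benzyloxy)-5,6,7,8,4'-pentamethoxyflavone | O=c1cc(-c2cc(OCc3ccccc3)c(OC)c(OCc3ccccc3)c2)oc2c(OC)c(OC)c(OC)c(OC)c12
A6 | alternative 3 | 2-iodo-3,4,5,6-tetramethoxyphenol | Oc1c(I)c(OC)c(OC)c(OC)c1OC
A7 | alternative 3 | 1,3-bis(benzyloxy)-5-ethynyl-2-methoxybenzene | C#Cc1cc(OCc2ccccc2)c(OC)c(OCc2ccccc2)c1
A8 | alternative 3 | carbon monoxide | [C-]#[O+]
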